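**Retrosynthetic overview**
- Target ⇐ α-substituted cyclohexenone: conjugate reduction with axial protonation sets the side-chain carbon, hydroxyl-directed ketone reduction sets the carbinol.
- That enone ⇐ α-unsubstituted enone + 2-oxopropane-1,3-diyl diacetate (Baylis–Hillman-type C–C bond); the enone ⇐ (2S,3S)-2-isopropenyl-3-methyl-3-vinylcyclohexanone by dehydrogenation.
- The cyclohexanone ⇐ spiro vinyl oxirane by a new palladium-catalysed asymmetric semipinacol ring expansion (five- to six-membered; forms the bond between the two adjacent stereocentres and sets the isopropenyl-bearing one).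
- The oxirane ⇐ (S)-2-ethenyl-2-methylcyclopentanone ⇐ 1-allenylcyclobutanol (palladium-catalysed asymmetric ring expansion, four- to five-membered; sets the quaternary centre) ⇐ cyclobutanone + 1-bromobut-2-yne.
- Ring order: one carbocycle only, grown cyclobutane → cyclopentanone → cyclohexanone.

Assumption: 1,3-dihydroxyacetone is weighed in as its commercial dimer.

**Step 1**
Reactants: 1 cyclobutanone; 2 1-bromobut-2-yne
Product: 4 1-(buta-2,3-dien-2-yl)cyclobutan-1-ol, via but-2-ynylzinc bromide 3 (not isolated)
Conditions: Zn dust, THF, 0 → 25 °C; aq NH4Cl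
Reagents that add atoms: none
Why: Barbier-type zinc-mediated propargylation, in which the but-2-ynylzinc species adds to the strained ketone by SE2' attack through its methyl-bearing carbon and so gives the tertiary α-methylallenyl carbinol; no stereocentre is formed.

**Step 2**
Reactants: 4 1-(buta-2,3-dien-2-yl)cyclobutan-1-ol
Product: 5 (2S)-2-ethenyl-2-methylcyclopentan-1-one
Conditions: Pd2(dba)3·CHCl3 (2.5 mol %), DACH-phenyl Trost ligand (7.5 mol %, the enantiomer that gives the (S)-ketone), PhCO2H (10 mol %), Et3N (10 mol %), ClCH2CH2Cl, 60 °C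
Reagents that add atoms: none
Why: Known reaction class (palladium-catalysed asymmetric Wagner–Meerwein/semipinacol ring expansion of allenylcyclobutanols): a Pd–H species adds to the allene to give a π-allylpalladium complex, a ring CH2 migrates to the methyl-bearing allyl terminus with relief of ring strain, and the chiral ligand discriminates the two allyl faces so that the quaternary centre is formed as S.

**Step 3**
Reactants: 5 (2S)-2-ethenyl-2-methylcyclopentan-1-one; 6 3-chloro-2-methylprop-1-ene
Product: 9 (4S)-4-ethenyl-4-methyl-2-(prop-1-en-2-yl)-1-oxaspiro[2.4]heptane, via chloroallylzinc chloride 7 (not isolated), via chlorohydrin 8 (not isolated)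
Conditions: 6, LiN(i-Pr)2, ZnCl2, THF, −78 °C; then 5, −78 → 0 °C; then t-BuOK, 0 → 25 °C
Reagents that add atoms: none
Why: Addition of an α-chloroallylzinc reagent to a ketone (SE2' through the chlorine-bearing carbon) gives the chlorohydrin, which the base closes to the vinyl oxirane (Darzens-type epoxide formation); the quaternary centre is untouched and the two new centres, formed as a mixture, are both erased in step 4.

**Step 4**
Reactants: 9 (4S)-4-ethenyl-4-methyl-2-(prop-1-en-2-yl)-1-oxaspiro[2.4]heptane
Product: 10 (2S,3S)-3-ethenyl-3-methyl-2-(prop-1-en-2-yl)cyclohexan-1-one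
Conditions: Pd2(dba)3·CHCl3 (2.5 mol %), DACH-phenyl Trost ligand (7.5 mol %, enantiomer chosen for the C2 configuration of 10), toluene, 25 °C
Reagents that add atoms: none
Why: Proposed new method: zerovalent palladium ionises the vinyl oxirane to a zwitterionic π-allylpalladium alkoxide whose faces equilibrate by π–σ–π exchange at the unsubstituted CH2 terminus, and the electron-rich quaternary ring carbon anti to palladium then migrates with retention to the internal allyl terminus (semipinacol 1,2-shift driven by C=O formation), so that all oxirane diastereomers converge and the chiral ligand, not the nearly isosteric methyl/vinyl pair, fixes C2 as S with the isopropenyl group generated directly; the closest known reaction type is the palladium-catalysed asymmetric Wagner–Meerwein shift of vinyl- and allenyl-cyclobutanols and the palladium-catalysed ring expansion of vinyl-substituted oxaspirohexanes, so far shown only with strain release in three- and four-membered rings.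

**Step 5**
Reactants: 10 (2S,3S)-3-ethenyl-3-methyl-2-(prop-1-en-2-yl)cyclohexan-1-one
Product: 12 (5S,6S)-5-ethenyl-5-methyl-6-(prop-1-en-2-yl)cyclohex-2-en-1-one, via lithium enolate 11 (not isolated)
Conditions: LiN(i-Pr)2, THF, −78 °C; then PhS(=N-t-Bu)Cl, −78 °C
Reagents that add atoms: none
Why: Kinetic deprotonation by the hindered amide occurs at the unhindered C6 methylene and not at the neopentylic C2 methine, and the enolate is dehydrogenated in the same flask by the Mukaiyama sulfinimidoyl chloride method (sulfur–carbon bond formation, then syn elimination, possible only towards C5); both stereocentres are untouched.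

**Step 6**
Reactants: 13 1,3-dihydroxypropan-2-one
Product: 14 2-oxopropane-1,3-diyl diacetate
Conditions: Ac2O, pyridine, 0 → 25 °C
Reagents that add atoms: acetic anhydride, CC(=O)OC(C)=O
Why: Acetylation of the two primary hydroxyl groups with pyridine as base and acyl-transfer catalyst; the dimer dissociates to the monomeric ketone under the reaction conditions.

**Step 7**
Reactants: 12 (5S,6S)-5-ethenyl-5-methyl-6-(prop-1-en-2-yl)cyclohex-2-en-1-one; 14 2-oxopropane-1,3-diyl diacetate
Product: 16 2-[(4S,5S)-4-ethenyl-4-methyl-6-oxo-5-(prop-1-en-2-yl)cyclohex-1-en-1-yl]-2-hydroxypropane-1,3-diyl diacetate, via chloro aldol 15 (not isolated)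
Conditions: TiCl4 (1.2 equiv), CH2Cl2, −78 → −30 °C; then Et3N, 0 °C
Reagents that add atoms: none
Why: TiCl4-mediated Baylis–Hillman-type reaction, in which chloride adds to C3 of the enone, the titanium enolate adds through C2 to the ketone (activated by two α-acyloxy groups and by chelation), and Et3N removes HCl from the chloro aldol to restore the enone; the carbinol carbon carries two identical arms, so no new stereocentre arises.

**Step 8**
Reactants: 16 2-[(4S,5S)-4-ethenyl-4-methyl-6-oxo-5-(prop-1-en-2-yl)cyclohex-1-en-1-yl]-2-hydroxypropane-1,3-diyl diacetate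
Product: 19 2-[(1R,2R,3S,4S)-4-ethenyl-2-hydroxy-4-methyl-3-(prop-1-en-2-yl)cyclohexyl]-2-hydroxypropane-1,3-diyl diacetate, via triethylsilyl enol ether 17 (not isolated), via hydroxy ketone 18 (not isolated)
Conditions: Et3SiH, RhCl(PPh3)3 (1 mol %), toluene, 50 °C; evaporate; AcOH/MeCN (1:1), 0 °C; then Me4NBH(OAc)3, −25 °C
Reagents that add atoms: none
Why: Rhodium-catalysed 1,4-hydrosilylation gives the enol silane regiospecifically, its protonation in AcOH occurs on the face opposite to the isopropenyl group (axial protonation of the half-chair that has the C4 methyl axial) and so places the side chain equatorial and cis to isopropenyl at C1, and the liberated β-hydroxy ketone is reduced by the Evans–Saksena method, in which the hydride of the alkoxytriacetoxyborohydride formed at the tertiary hydroxyl is delivered internally on the side-chain face and gives the equatorial C2 carbinol trans to both neighbours.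

**Compound list**
1 | cyclobutanone | O=C1CCC1 | starting material
2 | 1-bromobut-2-yne | CC#CCBr | starting material
3 | but-2-ynylzinc bromide | CC#CC[Zn]Br | intermediate
4 | 1-(buta-2,3-dien-2-yl)cyclobutan-1-ol | C=C=C(C)C1(O)CCC1 | intermediate
5 | (2S)-2-ethenyl-2-methylcyclopentan-1-one | C=C[C@]1(C)CCCC1=O | intermediate
6 | 3-chloro-2-methylprop-1-ene | C=C(C)CCl | starting material
7 | (3-chloro-2-methylprop-2-en-1-yl)zinc chloride | ClC=C(C)C[Zn]Cl | intermediate
8 | (2S)-1-(1-chloro-2-methylprop-2-en-1-yl)-2-ethenyl-2-methylcyclopentan-1-ol (mixture at the carbinol and chloride carbons; present as its zinc alkoxide) | C=C[C@]1(C)CCCC1(O)C(Cl)C(C)=C | intermediate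
9 | (4S)-4-ethenyl-4-methyl-2-(prop-1-en-2-yl)-1-oxaspiro[2.4]heptane (mixture at C2 and C3) | C=C[C@]1(C)CCCC12OC2C(C)=C | intermediate
10 | (2S,3S)-3-ethenyl-3-methyl-2-(prop-1-en-2-yl)cyclohexan-1-one | C=C[C@]1(C)CCCC(=O)[C@H]1C(=C)C | intermediate
11 | lithium (5S,6S)-5-ethenyl-5-methyl-6-(prop-1-en-2-yl)cyclohex-1-en-1-olate | C=C[C@]1(C)CCC=C([O-])[C@H]1C(=C)C.[Li+] | intermediate
12 | (5S,6S)-5-ethenyl-5-methyl-6-(prop-1-en-2-yl)cyclohex-2-en-1-one | C=C[C@]1(C)CC=CC(=O)[C@H]1C(=C)C | intermediate
13 | 1,3-dihydroxypropan-2-one | O=C(CO)CO | starting material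
14 | 2-oxopropane-1,3-diyl diacetate | CC(=O)OCC(=O)COC(C)=O | intermediate
15 | 2-[(3S,4S)-6-chloro-4-ethenyl-4-methyl-2-oxo-3-(prop-1-en-2-yl)cyclohexyl]-2-hydroxypropane-1,3-diyl diacetate (mixture at C1 and C6; present as its titanium alkoxide) | C=C[C@]1(C)CC(Cl)C(C(O)(COC(C)=O)COC(C)=O)C(=O)[C@H]1C(=C)C | intermediate
16 | 2-[(4S,5S)-4-ethenyl-4-methyl-6-oxo-5-(prop-1-en-2-yl)cyclohex-1-en-1-yl]-2-hydroxypropane-1,3-diyl diacetate | C=C[C@]1(C)CC=C(C(O)(COC(C)=O)COC(C)=O)C(=O)[C@H]1C(=C)C | intermediate
17 | 2-[(3S,4S)-4-ethenyl-4-methyl-3-(prop-1-en-2-yl)-2-[(triethylsilyl)oxy]cyclohex-1-en-1-yl]-2-hydroxypropane-1,3-diyl diacetate | C=C[C@]1(C)CCC(C(O)(COC(C)=O)COC(C)=O)=C(O[Si](CC)(CC)CC)[C@H]1C(=C)C | intermediate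
18 | 2-[(1S,3S,4S)-4-ethenyl-4-methyl-2-oxo-3-(prop-1-en-2-yl)cyclohexyl]-2-hydroxypropane-1,3-diyl diacetate | C=C[C@]1(C)CC[C@@H](C(O)(COC(C)=O)COC(C)=O)C(=O)[C@H]1C(=C)C | intermediate
19 | 2-[(1R,2R,3S,4S)-4-ethenyl-2-hydroxy-4-methyl-3-(prop-1-en-2-yl)cyclohexyl]-2-hydroxypropane-1,3-diyl diacetate | C=C[C@]1(C)CC[C@@H](C(O)(COC(C)=O)COC(C)=O)[C@H](O)[C@H]1C(=C)C | target

**Step count and risks**
Total: 8 steps. Longest linear sequence: 7 steps (1, 2, 3, 4, 5, 7, 8); step 6 is a one-step branch.

The three steps most likely to fail:

Step 4, the proposed new ring expansion. Without ring strain the 1,2-shift may be slow. The zwitterion may instead close on oxygen to a spiro-2,5-dihydrofuran or let the CH2 carbon migrate. Catalyst control over the isopropenyl-bearing centre may be modest, because the methyl/vinyl pair gives no substrate bias. The fallback uses known chemistry; it sets out from 5 and comes back at 10. The zinc reagent from 6 is added to 5 as in step 3, but the chlorohydrins are isolated without base and separated by chromatography. The epimers with the S-configured chloride carbon, (2S)-1-[(1S)-1-chloro-2-methylprop-2-en-1-yl]-2-ethenyl-2-methylcyclopentan-1-ol F1, are converted into the magnesium alkoxide with i-PrMgCl and warmed in benzene/THF. This is the classical magnesium halohydrin ring enlargement (Tiffeneau/Sisti type): chloride leaves with anti 1,2-shift of the quaternary ring carbon, which gives 10 with inversion at the chloride carbon. At most half of the material is used, and partial ionisation of the allylic chloride could erode the stereospecificity.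

Step 7, the TiCl4-mediated hydroxyalkylation of the enone with a ketone acceptor. Ketones are poor partners in Baylis–Hillman-type reactions, and the Lewis acid could trigger an ene reaction of the isopropenyl group with 14. The fallback sets out from 10 and comes back at 16. Kinetic silylation of 10 (LiN(i-Pr)2, Me3SiCl, −78 °C) gives trimethyl{[(5S,6S)-5-ethenyl-5-methyl-6-(prop-1-en-2-yl)cyclohex-1-en-1-yl]oxy}silane F2. Its Mukaiyama aldol addition to 14 (TiCl4, CH2Cl2, −78 °C) gives 2-[(3S,4S)-4-ethenyl-4-methyl-2-oxo-3-(prop-1-en-2-yl)cyclohexyl]-2-hydroxypropane-1,3-diyl diacetate F3, expected mainly as the C1 epimer of 18 because the electrophile enters anti to the isopropenyl group. That is also why a direct aldol is not used in the main route. IBX in DMSO at 70 °C then dehydrogenates F3, which erases C1 and gives 16.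

Step 8, the one-pot conjugate reduction, protonation and directed reduction. Two stereocentres are set in one flask; partial silylation of the tertiary hydroxyl would block the internal hydride delivery, and protonation of the enol silane could be unselective. The fallback sets out from 16 and comes back at 19. Conjugate reduction with [(Ph3P)CuH]6 in wet benzene gives the copper enolate, which is protonated in the flask, and 18 is isolated and purified. The ketone is then reduced by electron transfer with SmI2 in THF/MeOH at 0 °C; the samarium-chelated ketyl of the β-hydroxy ketone is protonated to the equatorial carbinol 19. This fallback makes no new compound (F0).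

**Further compounds**
F1 | step 4 | (2S)-1-[(1S)-1-chloro-2-methylprop-2-en-1-yl]-2-ethenyl-2-methylcyclopentan-1-ol (both C1 epimers) | C=C[C@]1(C)CCCC1(O)[C@@H](Cl)C(=C)C
F2 | step 7 | trimethyl{[(5S,6S)-5-ethenyl-5-methyl-6-(prop-1-en-2-yl)cyclohex-1-en-1-yl]oxy}silane | C=C[C@]1(C)CCC=C(O[Si](C)(C)C)[C@H]1C(=C)C
F3 | step 7 | 2-[(3S,4S)-4-ethenyl-4-methyl-2-oxo-3-(prop-1-en-2-yl)cyclohexyl]-2-hydroxypropane-1,3-diyl diacetate (C1 epimer mixture) | C=C[C@]1(C)CCC(C(O)(COC(C)=O)COC(C)=O)C(=O)[C@H]1C(=C)C
F0 | step 8 | none | none
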